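**Direct plan and its weak points**

A direct plan would build ring A last, by a Diels–Alder reaction with aromatising loss of methanol between the 1,1-dimethoxy-3-silyloxydiene A2 and the terminal ynone A3, which already carries ring B and the linker as a methoxy enone. It would then unmask the diketone from the aryl methoxy enone A4 with fluoride and aqueous acid.
- The passage from ketene dithioacetal A1 to diene A2 would be weak. A double exchange of methylthio for methoxy under hot methoxide on a tetrasubstituted push–pull alkene has little precedent, retro-Claisen cleavage would compete, and the acyl ketene acetal and its silyl dienol ether would be too hydrolysis-prone to purify.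
- The four-operation run-up to A3 (enol etherification, silylation, Weinreb amide, ethynyl Grignard addition) would be weak. It would form a single C–C bond and end in a polymerisation-prone terminal ynone that needs an excess of the fragile diene.
- The closing acid hydrolysis of the methoxy enone of A4 would be weak. It would take place next to a freshly freed ortho-prenylphenol, where chroman formation would threaten the finished skeleton.

**Retrosynthetic overview of the new route**

- The hard feature is ring A: four contiguous substituents, C1' (acyl), C2' (OMe), C3' (prenyl) and C4' (OH), with the prenyl group wedged between two oxygens that must be told apart.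
- Key disconnection: ring A is cut at C2'–C3', C4'–C5' and C1'–C2' into siloxyalkyne 4 (C3', C4', prenyl, silyl ether) and the vinylketene from diazo ketone 7 (C2' as ketene carbon, C5', C6', and C1' with its ester). A Danheiser benzannulation joins them.
- Second disconnection: the C1–C2 bond of the propanedione, by Claisen condensation of ring A ester 12 with the enolate of ring B ketone 14. Ring A is closed first from open-chain parts, ring B is bought, the linker comes last.
- The design uses no ketene acetal and no enol ether. The two ring A oxygens differ by origin (ketene carbonyl gives the phenol that is methylated, ynol ether gives the silyl ether). The ortho-prenylphenol is freed only in a final buffered fluoride step, so it never meets acid.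

Key step: step 3

Assumption: ethyl 4-methylpent-3-enoate 1 and methyl (E)-4-oxopent-2-enoate 5 are taken as catalogue compounds; 1 would otherwise follow from 4-methylpent-3-enoic acid by Fischer esterification.

**Route**

Step 1
Reactants: 1 ethyl 4-methylpent-3-enoate
Product: 4 triisopropyl[(5-methylhex-4-en-1-yn-1-yl)oxy]silane, via lithium dibromoenolate 2 (not isolated), via lithium ynolate 3 (not isolated)
Conditions: CH2Br2 (2.2 equiv), lithium 2,2,6,6-tetramethylpiperidide (2.1 equiv), THF, −78 °C; n-BuLi, −78 → 25 °C; then i-Pr3SiCl, −78 °C → rt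
Reagents that add atoms: dibromomethane, BrCBr; chlorotriisopropylsilane, CC(C)[Si](Cl)(C(C)C)C(C)C
Why: Kowalski ester homologation stopped at the ynolate stage: dibromomethyllithium adds to the ester, enolate 2 undergoes bromine–lithium exchange and 1,2-shift to ynolate 3, and the bulky silyl chloride should trap 3 on oxygen, the isolated trisubstituted alkene being inert.

Step 2
Reactants: 5 methyl (E)-4-oxopent-2-enoate
Product: 7 methyl (E)-5-diazo-4-oxopent-2-enoate, via trifluoroacetyl diketone 6 (not isolated)
Conditions: LiN(SiMe3)2 (1.1 equiv), THF, −78 °C, slow addition of 5; CF3CO2CH2CF3; then MsN3, Et3N, H2O (1 equiv), MeCN, rt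
Reagents that add atoms: methanesulfonyl azide, CS(=O)(=O)N=[N+]=[N-]; 2,2,2-trifluoroethyl trifluoroacetate, O=C(OCC(F)(F)F)C(F)(F)F (atoms only in intermediate 6)
Why: Detrifluoroacetylative diazo transfer (Claisen trifluoroacetylation of the kinetic enolate at the only enolisable position, then transfer of the diazo group with loss of the trifluoroacetyl group), the standard entry to α,β-unsaturated diazomethyl ketones, for which acylation of diazomethane fails through pyrazoline formation.

Step 3
Reactants: 7 methyl (E)-5-diazo-4-oxopent-2-enoate; 4 triisopropyl[(5-methylhex-4-en-1-yn-1-yl)oxy]silane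
Product: 11 methyl 2-hydroxy-3-(3-methylbut-2-en-1-yl)-4-(triisopropylsilyloxy)benzoate, via vinylketene 8 (not isolated), via 4-vinylcyclobutenone 9 (not isolated), via dienylketene 10 (not isolated)
Conditions: 7 (1.0 equiv), 4 (1.3 equiv), degassed ClCH2CH2Cl, hν (300 nm), rt; then 80 °C
Reagents that add atoms: none
Why: Irradiation should trigger a Wolff rearrangement of 7 (loss of N2, 1,2-shift of the alkenyl group) to the (E)-vinylketene 8, whose electrophilic ketene carbon is attacked by the nucleophilic, prenyl-bearing carbon of ynol ether 4 in a regiospecific [2+2] cycloaddition to 4-vinylcyclobutenone 9; heating then opens 9 by 4π electrocyclic cleavage to dienylketene 10, which closes by 6π electrocyclisation and tautomerises to phenol 11. The closest known reaction type is the Danheiser benzannulation in its diazo ketone variant, which turns α,β-unsaturated diazomethyl ketones and siloxyalkynes into resorcinol monosilyl ethers. Ring A closes as a six-membered carbocycle in an intermolecular, formally [4+2] mode, the bonds C2'–C3' and C4'–C5' coming from the [2+2] step and C1'–C2' from the 6π closure. No stereocentre remains, since the sp3 carbon of 9 is transient. The step needs regioselectivity and chemoselectivity: the polarity of ketene and ynol ether forces the prenyl group between the new hydroxyl (C2', from the ketene carbonyl) and the silyl ether (C4'), the ketene should take the electron-rich alkyne far faster than the trisubstituted alkene, and the E enoate both points the ester outwards in the 6π step and cannot close to a 2-pyranone.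

Step 4
Reactants: 11 methyl 2-hydroxy-3-(3-methylbut-2-en-1-yl)-4-(triisopropylsilyloxy)benzoate
Product: 12 methyl 2-methoxy-3-(3-methylbut-2-en-1-yl)-4-(triisopropylsilyloxy)benzoate
Conditions: MeI (3 equiv), K2CO3 (2 equiv), acetone, reflux
Reagents that add atoms: iodomethane, CI
Why: Williamson O-methylation of the only free phenol, under carbonate in acetone, which should be too mild to cleave the hindered aryl triisopropylsilyl ether.

Step 5
Reactants: 13 1-(4-hydroxyphenyl)ethan-1-one
Product: 14 1-[4-(triisopropylsilyloxy)phenyl]ethan-1-one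
Conditions: i-Pr3SiCl (1.2 equiv), imidazole (2 equiv), DMF, rt
Reagents that add atoms: chlorotriisopropylsilane, CC(C)[Si](Cl)(C(C)C)C(C)C
Why: Imidazole-mediated silylation of a phenol, which removes the acidic proton before enolate formation and matches the silyl group already on ring A, so that one reagent frees both phenols at the end.

Step 6
Reactants: 14 1-[4-(triisopropylsilyloxy)phenyl]ethan-1-one; 12 methyl 2-methoxy-3-(3-methylbut-2-en-1-yl)-4-(triisopropylsilyloxy)benzoate
Product: 16 1-[2-methoxy-3-(3-methylbut-2-en-1-yl)-4-(triisopropylsilyloxy)phenyl]-3-[4-(triisopropylsilyloxy)phenyl]propane-1,3-dione, via lithium enolate 15 (not isolated)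
Conditions: 14 (1.1 equiv), LiN(SiMe3)2 (2.3 equiv), THF, −78 °C; then 12, −78 °C → rt; cold sat. aq. NH4Cl
Reagents that add atoms: none
Why: Crossed Claisen condensation of a preformed lithium enolate with a non-enolisable aryl ester, driven by deprotonation of the diketone by the second equivalent of base; the para silyl ether keeps the ester electrophilic.

Step 7
Reactants: 16 1-[2-methoxy-3-(3-methylbut-2-en-1-yl)-4-(triisopropylsilyloxy)phenyl]-3-[4-(triisopropylsilyloxy)phenyl]propane-1,3-dione
Product: 17 1-[4-hydroxy-2-methoxy-3-(3-methylbut-2-en-1-yl)phenyl]-3-(4-hydroxyphenyl)propane-1,3-dione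
Conditions: Bu4NF (2.4 equiv), AcOH (2.4 equiv), THF, 0 °C → rt
Reagents that add atoms: none
Why: Fluoride-mediated desilylation of both aryl silyl ethers, buffered with acetic acid, so that the ortho-prenylphenol is freed without mineral acid and cannot cyclise to a chroman.

**Compound list**

1 | ethyl 4-methylpent-3-enoate | CCOC(=O)CC=C(C)C | starting material
2 | lithium 1,1-dibromo-5-methylhexa-1,4-dien-2-olate | [Li+].[O-]C(CC=C(C)C)=C(Br)Br | intermediate (not isolated)
3 | lithium 5-methylhex-4-en-1-yn-1-olate | [Li+].[O-]C#CCC=C(C)C | intermediate (not isolated)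
4 | triisopropyl[(5-methylhex-4-en-1-yn-1-yl)oxy]silane | CC(C)=CCC#CO[Si](C(C)C)(C(C)C)C(C)C | intermediate
5 | methyl (E)-4-oxopent-2-enoate | COC(=O)/C=C/C(C)=O | starting material
6 | methyl (E)-7,7,7-trifluoro-4,6-dioxohept-2-enoate | COC(=O)/C=C/C(=O)CC(=O)C(F)(F)F | intermediate (not isolated)
7 | methyl (E)-5-diazo-4-oxopent-2-enoate | COC(=O)/C=C/C(=O)C=[N+]=[N-] | intermediate
8 | methyl (2E)-5-oxopenta-2,4-dienoate | COC(=O)/C=C/C=C=O | intermediate (not isolated)
9 | methyl (2E)-3-[3-(3-methylbut-2-en-1-yl)-4-oxo-2-(triisopropylsilyloxy)cyclobut-2-en-1-yl]prop-2-enoate (racemic) | COC(=O)/C=C/C1C(O[Si](C(C)C)(C(C)C)C(C)C)=C(CC=C(C)C)C1=O | intermediate (not isolated)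
10 | methyl (2E,4E)-6-(3-methylbut-2-en-1-yl)-7-oxo-5-(triisopropylsilyloxy)hepta-2,4,6-trienoate | COC(=O)/C=C/C=C(/O[Si](C(C)C)(C(C)C)C(C)C)C(CC=C(C)C)=C=O | intermediate (not isolated)
11 | methyl 2-hydroxy-3-(3-methylbut-2-en-1-yl)-4-(triisopropylsilyloxy)benzoate | COC(=O)c1ccc(O[Si](C(C)C)(C(C)C)C(C)C)c(CC=C(C)C)c1O | intermediate
12 | methyl 2-methoxy-3-(3-methylbut-2-en-1-yl)-4-(triisopropylsilyloxy)benzoate | COC(=O)c1ccc(O[Si](C(C)C)(C(C)C)C(C)C)c(CC=C(C)C)c1OC | intermediate
13 | 1-(4-hydroxyphenyl)ethan-1-one | CC(=O)c1ccc(O)cc1 | starting material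
14 | 1-[4-(triisopropylsilyloxy)phenyl]ethan-1-one | CC(=O)c1ccc(O[Si](C(C)C)(C(C)C)C(C)C)cc1 | intermediate
15 | lithium 1-[4-(triisopropylsilyloxy)phenyl]ethen-1-olate | [Li+].[O-]C(=C)c1ccc(O[Si](C(C)C)(C(C)C)C(C)C)cc1 | intermediate (not isolated)
16 | 1-[2-methoxy-3-(3-methylbut-2-en-1-yl)-4-(triisopropylsilyloxy)phenyl]-3-[4-(triisopropylsilyloxy)phenyl]propane-1,3-dione | COc1c(C(=O)CC(=O)c2ccc(O[Si](C(C)C)(C(C)C)C(C)C)cc2)ccc(O[Si](C(C)C)(C(C)C)C(C)C)c1CC=C(C)C | intermediate
17 | 1-[4-hydroxy-2-methoxy-3-(3-methylbut-2-en-1-yl)phenyl]-3-(4-hydroxyphenyl)propane-1,3-dione | COc1c(C(=O)CC(=O)c2ccc(O)cc2)ccc(O)c1CC=C(C)C | target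

**Step count and risks**

Total steps: 7. Longest linear sequence: 5 (step 1 or 2, then 3, 4, 6, 7).

Most likely to fail, first: step 3. The enoate may photoisomerise to its Z form, after which the ketene would close by oxa-6π cyclisation to a 2-pyranone, or the ketene may dimerise faster than it finds the ynol ether. The fallback sets out from siloxyalkyne 4 and comes back at diketone 16; it takes the ester out of the ketene and installs the carbonyl carbon after ring formation:
- Thermal benzannulation of 4 with cyclobut-2-en-1-one F1 (PhMe, 80 → 110 °C) should give 2-(3-methylbut-2-en-1-yl)-3-(triisopropylsilyloxy)phenol F2.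
- Magnesium-mediated ortho-formylation (MgCl2, Et3N, paraformaldehyde, MeCN, reflux) can enter only the one free ortho position and should give 2-hydroxy-3-(3-methylbut-2-en-1-yl)-4-(triisopropylsilyloxy)benzaldehyde F3.
- Methylation (MeI, K2CO3, acetone) should give 2-methoxy-3-(3-methylbut-2-en-1-yl)-4-(triisopropylsilyloxy)benzaldehyde F4.
- Aldol addition of lithium enolate 15 (THF, −78 °C) should give racemic 3-hydroxy-3-[2-methoxy-3-(3-methylbut-2-en-1-yl)-4-(triisopropylsilyloxy)phenyl]-1-[4-(triisopropylsilyloxy)phenyl]propan-1-one F5, and Dess–Martin oxidation should give 16.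

Second: step 2. The enolate of 5 may add to unreacted enone ester (anionic oligomerisation) before it is trifluoroacetylated. The fallback sets out from 5 and comes back at 7 without any enolate:
- Riley oxidation of the methyl group (SeO2, dioxane–H2O, reflux) should give methyl (E)-4,5-dioxopent-2-enoate F6.
- Condensation with tosylhydrazide at the aldehyde (MeOH, 0 °C) should give methyl (2E)-5-[(4-methylbenzenesulfonyl)hydrazinylidene]-4-oxopent-2-enoate F7.
- Bamford–Stevens-type loss of sulfinate (Et3N, CH2Cl2, 0 °C) should give 7.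

Third: step 1. The β,γ-unsaturated ester may be deprotonated at its α-position instead of taking up the carbenoid, with alkene migration, or the ynolate may be silylated on carbon. The fallback sets out from ester 1 and comes back at lithium ynolate 3, which is silylated as in step 1; the ynolate is made by oxidation of an acetylide, not by carbenoid rearrangement:
- Reduction (i-Bu2AlH, CH2Cl2, −78 °C) should give 4-methylpent-3-enal F8.
- Corey–Fuchs olefination (CBr4, PPh3, CH2Cl2, 0 °C) should give 1,1-dibromo-5-methylhexa-1,4-diene F9.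
- n-BuLi (2 equiv, THF, −78 °C) should give lithium 5-methylhex-4-en-1-yn-1-ide F10.
- Oxidation of F10 with LiOOt-Bu (from t-BuOOH and LiN(SiMe3)2) should give 3.

**Further compounds**

F1 | step 3 | cyclobut-2-en-1-one | O=C1C=CC1
F2 | step 3 | 2-(3-methylbut-2-en-1-yl)-3-(triisopropylsilyloxy)phenol | CC(C)=CCc1c(O)cccc1O[Si](C(C)C)(C(C)C)C(C)C
F3 | step 3 | 2-hydroxy-3-(3-methylbut-2-en-1-yl)-4-(triisopropylsilyloxy)benzaldehyde | O=Cc1ccc(O[Si](C(C)C)(C(C)C)C(C)C)c(CC=C(C)C)c1O
F4 | step 3 | 2-methoxy-3-(3-methylbut-2-en-1-yl)-4-(triisopropylsilyloxy)benzaldehyde | COc1c(C=O)ccc(O[Si](C(C)C)(C(C)C)C(C)C)c1CC=C(C)C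
F5 | step 3 | 3-hydroxy-3-[2-methoxy-3-(3-methylbut-2-en-1-yl)-4-(triisopropylsilyloxy)phenyl]-1-[4-(triisopropylsilyloxy)phenyl]propan-1-one (racemic) | COc1c(C(O)CC(=O)c2ccc(O[Si](C(C)C)(C(C)C)C(C)C)cc2)ccc(O[Si](C(C)C)(C(C)C)C(C)C)c1CC=C(C)C
F6 | step 2 | methyl (E)-4,5-dioxopent-2-enoate | COC(=O)/C=C/C(=O)C=O
F7 | step 2 | methyl (2E)-5-[(4-methylbenzenesulfonyl)hydrazinylidene]-4-oxopent-2-enoate | COC(=O)/C=C/C(=O)/C=N/NS(=O)(=O)c1ccc(C)cc1
F8 | step 1 | 4-methylpent-3-enal | O=CCC=C(C)C
F9 | step 1 | 1,1-dibromo-5-methylhexa-1,4-diene | BrC(Br)=CCC=C(C)C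
F10 | step 1 | lithium 5-methylhex-4-en-1-yn-1-ide | [Li+].[C-]#CCC=C(C)C
A1 | direct plan | 3-[bis(methylsulfanyl)methylidene]-6-methylhept-5-en-2-one | CC(=O)C(CC=C(C)C)=C(SC)SC
A2 | direct plan | 1,1-dimethoxy-2-(3-methylbut-2-en-1-yl)-3-(trimethylsilyloxy)buta-1,3-diene | C=C(O[Si](C)(C)C)C(CC=C(C)C)=C(OC)OC
A3 | direct plan | (E)-1-[4-(tert-butyldimethylsilyloxy)phenyl]-1-methoxypent-1-en-4-yn-3-one | C#CC(=O)/C=C(/OC)c1ccc(O[Si](C)(C)C(C)(C)C)cc1
A4 | direct plan | (E)-3-[4-(tert-butyldimethylsilyloxy)phenyl]-1-[4-hydroxy-2-methoxy-3-(3-methylbut-2-en-1-yl)phenyl]-3-methoxyprop-2-en-1-one | COc1c(C(=O)/C=C(/OC)c2ccc(O[Si](C)(C)C(C)(C)C)cc2)ccc(O)c1CC=C(C)C
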